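A small charge of nucleophile, 1.05 equivalents on the electrophile, goes slowly into a flask holding free base, and every coupling sets acid free.

    acid set free + free base ⇌ salt of the base, settled at all times (K1 = 12000 /M)
    electrophile + nucleophile → acid set free + target (k2 = 3.3 × 10⁻⁴ /M/s)
    nucleophile + acid set free ⇌ protonated nucleophile, settled at all times (K3 = 2.5 × 10⁵ /M)
    electrophile ⇌ dormant form (K4 = 0.20, k4 = 5.9 × 10⁻⁶ /s)
    nucleophile + target → over-reaction product (k5 = 1.1 × 10⁻⁴ /M/s)
    electrophile + acid set free → side product (k6 = 9.7 × 10⁻⁴ /M/s)

electrophile 0.028 M; nucleophile 0.0294 M (fed, over 30 h); free base 0.0280 M; time 10 d; the fed solution adds 0.10 times the starting volume

- part of the electrophile that has reacted at 10 d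
- share of the unused nucleophile that is free and not bound as protonated nucleophile, at 10 d

- amounts are per litre of the starting volume; all of the dose is in the solution fed
- what has gone from electrophile into another species counts as reacted, even if it can come back
- run time (flask): 10 d

All amounts below are fractions of the electrophile charge, which in this flask equals the free base charge.

*Who takes the acid first?* The nucleophile, because it binds acid more strongly than the free base does, by a factor of 20.8. So early on each coupling costs two nucleophile: one to react, one to hold the acid.

*How far does that reach?* To the stall point, the part of the electrophile coupled when the nucleophile charge is paid out at two per coupling and the free base has taken nothing: 52.5%. At that price the nucleophile is the limiting reagent.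

*Is that a wall?* No, and there are two leaks. Over-reaction takes nucleophile without setting acid free. The dormant form balances with the electrophile quickly, in 0.227 d, so the race of over-reaction against coupling costs 8.78% up to the stall point. Meanwhile the free base does take acid.

*How fast?* Call s the part of the free base carrying acid. Past the stall point, free nucleophile shrinks as s grows, and each further coupling moves two acids onto the base, so s grows as the root of time. That clock must not start at the end of the feed, since the gap to the stall point closes with a time constant of 1.74 d, reckoned from the coupling rate near that point at two nucleophile per coupling. As my own allowance, I start it 2 of those time constants after the feed, which leaves 5.27 d and gives 35.6%. The shrinking store of unloaded base trims that to 28.6%.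

*What do you commit to?* Coupling reaches 62.4%. Counting the dormant share as reacted gives c = 68.7%, and the buffer gives fr = 10.7%.

The forecast says 64% and 13%, since the nucleophile, in its words, “takes up the released acid first”. The simulation gives 67.0% and 10.7%.

What to watch is the race for nucleophile: coupling used it 6.2 times as fast as over-reaction at 1.52 d, but 2.0 times as fast at 10.0 d. At that later time target and over-reaction product in the flask hold 59.8% of the electrophile, more than the stall point of 52.5%. The neighbour flask with 0.12 M of nucleophile has a stall point of 214%, above the whole electrophile charge; there 0.0104% of the electrophile is left and over-reaction product holds 96.4%.

The numbers of this flask are assumed; no experiment stands behind them.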